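The numbers are made up; the flask was simulated.

Time is what you watch on this run: the set-ups below differ in vessel and in how long the mixture stays in it.

    starting material + free catalyst ⇌ free catalyst + open intermediate (K1 = 0.51, k1 = 2.1 L mol⁻¹ s⁻¹)
    coupling partner + second catalyst + open intermediate → second catalyst + product (k2 = 110 L² mol⁻² s⁻¹)
    2 coupling partner → homo dimer (k3 = 0.092 L mol⁻¹ s⁻¹)
    open intermediate + capture agent → trapped intermediate (k4 = 6.5 L mol⁻¹ s⁻¹)

the same everywhere: starting material 38 mM; coupling partner 114 mM; capture agent 0.760 mM; free catalyst 3.8 mM; second catalyst 0.76 mM

| charge | remark | time |
|---|---|---|
| north | a single well-mixed tank run continuously and read at steady state, 80 s in it on average |  |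
| north-west | plug flow through a tube for 80 s, no back-mixing | 80 s |
| east | a single well-mixed tank run continuously and read at steady state, 400 s in it on average |  |
| south-east | a closed flask charged with all of it at once and left for 80 s | 80 s |

- the set-up with the highest amount of product at the outlet or at the end, in percent of the starting material put in ("none" if the first two lie within 2 percentage points) (north / north-west / east / south-east / none)
- amount of product at the outlet or at the end, in percent of the starting material put in, north
- amount of product at the outlet or at the end, in percent of the starting material put in, north-west
- amount of product at the outlet or at the end, in percent of the starting material put in, east
- amount of product at the outlet or at the end, in percent of the starting material put in, south-east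

- a doubled species enters its step squared and goes two at a time
- the stated concentrations are those of everything mixed, before any reaction; amounts are the same in each set-up
- run time (north-west): 80 s

- At the very start the coupling step stands still, since no open intermediate exists yet. My yardstick is therefore a full rate: the coupling step with the coupling partner as charged and c(open intermediate) at its equilibrium value of 12.8 mM, which gives 0.122 mM s⁻¹.
- The first brake is the dimer step. The coupling partner has a first half-life of 47.7 s by that step, so over the closed flask's 80 s its factor on the rate averages 0.587.
- The second brake is the lag of the open intermediate. The free catalyst stands on both sides of the opening step, so that step is pseudo-first-order in starting material forward and in open intermediate back, and it relaxes at 0.0236 s⁻¹, which averages to a factor of 0.551.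
- I count the capture agent's charge as taken out of the open intermediate, a factor of 0.941.
- Multiplying these averages is a shortcut, but it gives the quantity to carry: the full-rate seconds, meaning the time at the full rate that would make the same product. I get 24.3 s for the closed flask, and the tube has the same history, so both come to 7.83%.
- A tank runs at its outlet state. In east the partner's factor is 0.291, which gives 98.9 s, while north gets 26.1 s. East has more full-rate seconds than the others, so I commit to east, at 31.8%.
- The forecast names east, with 6.9% for north, 6.3% for north-west, 22.1% for east and 6.3% for south-east, holding that “the long residence time outweighs”.
- The simulation gives east, with 6.88% for north, 6.14% for north-west, 22.1% for east and 6.14% for south-east.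
- My order stands, but my amounts run high: the closed flask delivered 19.1 s of full-rate seconds against my 24.3 s, and east delivered 68.8 s against my 98.9 s. Read the same closed flask at 30 s instead. With the capture factor left as it was, the reckoning gives 6.21 s of full-rate seconds, hence 2.00% of product, and that flask reads 1.77%.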